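**Strategy.** Clerodane numbering is used. Ring A (C1–C5, C10) is closed last by an anionic oxy-Cope rearrangement. The precursor is a bicyclo[2.2.2]octenol in which ring B already exists and a temporary C2–C7 bond places a 1-methoxyallenyl carbinol (C2) next to the methoxy-bearing bridgehead C7. The [3,3] shift breaks C2–C7 and forms C4–C5. In one operation it gives the cis-decalin, the quaternary C5 (relayed from C10), the C4 exocyclic methylene, the C2/C3 dioxygenation and the C7 oxygen as an enol ether. It exploits the 1,6-relationship of the C2 and C7 oxygens across the C5–C10 ring fusion, with C6 as the link.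

Key step: step 12

Numbering: ring A = C1–C5, C10; ring B = C5–C10; side chain C11–C15 on C9 (C16 = methyl on C13); C17 = methyl on C8; C18 = exocyclic CH2 on C4; C19 = methyl on C5; C20 = methyl on C9.

Assumption: (R,R)-1-naphthyl-TADDOL is taken to give the shown C8/C9 configuration in step 3; if the sense of induction is the reverse, the antipodal diol is used.

Step 1
Reactants: 1 methyl hydrogen (R)-3-methylglutarate
Product: 2 methyl (3S)-4-iodo-3-methylbutanoate
Conditions: PhI(OAc)2, I2, cyclohexane, hν (tungsten lamp), reflux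
Reagents that add atoms: iodine, II
Why: Hunsdiecker-type decarboxylative iodination through the acyl hypoiodite and a primary alkyl radical; the stereocentre lies one carbon away from the radical and is untouched (the descriptor changes only by priority).

Step 2
Reactants: 2 methyl (3S)-4-iodo-3-methylbutanoate
Product: 3 [(2S)-4-methoxy-2-methyl-4-oxobutyl]triphenylphosphonium iodide
Conditions: PPh3, MeCN, 85 °C, sealed tube
Reagents that add atoms: triphenylphosphine, c1ccc(cc1)P(c1ccccc1)c1ccccc1
Why: SN2 quaternisation of the phosphine by the primary iodide (phosphonium salt formation), with no stereocentre involved.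

Step 3
Reactants: 4 (1E)-3-(tert-butyldimethylsilyloxy)-N,N-dimethylbuta-1,3-dien-1-amine; 5 (2E)-2-methylbut-2-enal
Product: 6 (1S,2R,6R)-4-(tert-butyldimethylsilyloxy)-2-(dimethylamino)-1,6-dimethylcyclohex-3-ene-1-carbaldehyde (endo adduct; ring C1 = C9, C6 = C8, CHO = C11)
Conditions: (R,R)-1-naphthyl-TADDOL (20 mol %), toluene, −60 °C
Reagents that add atoms: none
Why: Hydrogen-bond-catalysed enantioselective Diels–Alder reaction in which the amino terminus of the diene bonds to the aldehyde α-carbon, the E geometry of 5 fixes the C17 and C20 methyls cis, and the diol-bound aldehyde face sets the absolute configuration of C9 and C8 (the amino-bearing centre is lost in step 5).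

Step 4
Reactants: 6 the aldehyde of step 3; 3 the phosphonium iodide
Product: 7 methyl (3S,4Z)-5-[(1R,2R,6R)-4-(tert-butyldimethylsilyloxy)-2-(dimethylamino)-1,6-dimethylcyclohex-3-en-1-yl]-3-methylpent-4-enoate
Conditions: KN(SiMe3)2, THF, −78 °C; then 6, −78 → 0 °C
Reagents that add atoms: none
Why: Wittig olefination with a non-stabilised ylide on an aldehyde that has no α-hydrogen; the Z geometry is of no consequence because the alkene is saturated in step 5.

Step 5
Reactants: 7 the Z-alkene of step 4
Product: 9 methyl (3R)-5-[(1S,6R)-1,6-dimethyl-4-oxocyclohex-2-en-1-yl]-3-methylpentanoate, via saturated silyl enol ether 8 (not isolated)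
Conditions: 2-nitrobenzenesulfonylhydrazide, Et3N, CH2Cl2, 23 °C; then 1 M HCl, THF, 0 → 23 °C
Reagents that add atoms: none
Why: Diimide reduction saturates the disubstituted alkene and spares the trisubstituted silyl enol ether, after which acid hydrolysis and E1cB loss of dimethylamine unveil the 4,4-disubstituted enone.

Step 6
Reactants: 9 the enone of step 5
Product: 10 methyl (3R)-5-[(1R,6S)-5-hydroxy-1,6-dimethyl-4-oxocyclohex-2-en-1-yl]-3-methylpentanoate (C7–OH trans to the C17 methyl)
Conditions: LiN(i-Pr)2, THF, −78 °C; then 2-(phenylsulfonyl)-3-phenyloxaziridine, −78 °C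
Reagents that add atoms: 2-(phenylsulfonyl)-3-phenyloxaziridine, O=S(=O)(N1OC1c1ccccc1)c1ccccc1
Why: Kinetic α′-deprotonation (quaternary C9 leaves no γ-hydrogen) followed by electrophilic enolate hydroxylation anti to the C17 methyl; this centre is planarised again in step 8, so its configuration does not matter.

Step 7
Reactants: 10 the α′-hydroxy enone
Product: 11 methyl (3R)-5-[(1R,6S)-5-methoxy-1,6-dimethyl-4-oxocyclohex-2-en-1-yl]-3-methylpentanoate
Conditions: MeI, Ag2O, MeCN, 23 °C, dark
Reagents that add atoms: iodomethane, CI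
Why: Purdie methylation (silver oxide-mediated O-alkylation) of the α-hydroxy ketone under non-basic conditions that avoid enolisation or retro-aldol cleavage.

Step 8
Reactants: 11 the α′-methoxy enone; 12 2,3-dibromoprop-1-ene
Product: 13 methyl (3R)-5-[5-(2-bromoprop-2-en-1-yl)-5-methoxy-1,6-dimethyl-4-oxocyclohex-2-en-1-yl]-3-methylpentanoate (bromoallyl arm trans to the C17 methyl, cis to the C11 chain)
Conditions: LiN(i-Pr)2, THF–DMPU, −78 °C; then 12, −78 → −30 °C
Reagents that add atoms: none
Why: Alkylation of the cross-conjugated α′-enolate by the allylic bromide, which enters anti to the adjacent C17 methyl (1,2-induction) and so sets quaternary C7 with the arm on the face of the C11 chain.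

Step 9
Reactants: 13 the vinyl bromide of step 8
Product: 14 methyl (3R)-5-[4-methoxy-2,3-dimethyl-6-methylidene-8-oxobicyclo[2.2.2]octan-2-yl]-3-methylpentanoate (bicyclooctane C1 = C10, C2 = C9, C3 = C8, C4 = C7, C6 = C5, C8 = C2 of the target)
Conditions: Pd(OAc)2 (10 mol %), PPh3, HCO2Na, Et4NCl, DMF, 80 °C
Reagents that add atoms: none
Why: Intramolecular reductive Heck cyclisation in which the vinylpalladium adds 6-exo to the enone β-carbon C10 on the only face the tether can reach and formate reduces the palladium enolate, so C10 is set by C7.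

Step 10
Reactants: 14 the exocyclic alkene
Product: 15 methyl (3R)-5-[4-methoxy-2,3,6-trimethyl-8-oxobicyclo[2.2.2]oct-5-en-2-yl]-3-methylpentanoate (C5=C6 alkene bridge syn to the chain; C17 and C20 methyls syn to the ketone bridge)
Conditions: RhCl3·3H2O (5 mol %), MeOH–toluene, 65 °C
Reagents that add atoms: none
Why: Rhodium hydride-mediated alkene isomerisation moves the double bond to the trisubstituted endocyclic position C5=C6, the only one open because a double bond toward bridgehead C10 is excluded.

Step 11
Reactants: 15 the bridged ketone; 16 methoxyallene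
Product: 17 methyl (3R)-5-[8-hydroxy-4-methoxy-8-(1-methoxypropa-1,2-dien-1-yl)-2,3,6-trimethylbicyclo[2.2.2]oct-5-en-2-yl]-3-methylpentanoate (allenyl group syn to the C5=C6 bridge)
Conditions: 16, n-BuLi, THF, −78 °C; then 15, −78 °C
Reagents that add atoms: none
Why: 1,2-Addition of 1-lithio-1-methoxyallene to the ketone at −78 °C, faster than attack on the remote ester; the C17 and C20 methyls block the ketone face turned toward C8–C9, so the nucleophile enters from the side of the alkene bridge and ends syn to it.

Step 12
Reactants: 17 the allenyl carbinol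
Product: 19 ring A enol pivalate (cis-decalin: C2–OPiv, C3–OMe, C4=C18, C6=C7–OMe), via potassium enolate 18 (not isolated)
Conditions: KN(SiMe3)2 (1.1 equiv), 18-crown-6, THF, −78 → 0 °C; then PivCl, −78 °C
Reagents that add atoms: pivaloyl chloride, CC(C)(C)C(Cl)=O
Why: The crown-ether-separated tertiary alkoxide at C2 triggers an anionic oxy-Cope [3,3]-sigmatropic shift across the 1,5-diene C4=C3–C2–C7–C6=C5 (C4 is the central allene carbon): the strained C2–C7 bond breaks, C4–C5 forms, and the resulting potassium enolate (O–C2=C3) is O-acylated by PivCl. The closest known reaction type is the anionic oxy-Cope rearrangement of 2-vinylbicyclo[2.2.2]oct-5-en-2-ols to cis-decalinones, together with the Cope rearrangement of 1,2,6-trienes through the central allene carbon. Ring A (C1–C5, C10) is closed by this single suprafacial C4–C5 bond formation in a boat-shaped six-centre pericyclic transition state, while the temporary ring C1–C2–C7–C6–C5–C10 is opened and ring B is unchanged. The only new stereocentre, quaternary C5, is controlled by bridgehead C10 and the bicyclic frame: C4 can reach C5 only on the alkene face that carries the C1–C2 bridge, so C4 and C1 end cis on ring B, with the configuration relative to C9 already fixed in steps 8 and 9. The step needs the [3,3] shift to outrun 5-endo attack of the alkoxide on C18 and retro-addition of the allenyl anion; this is secured by the strain released on opening the bicyclooctene, by the syn placement of the allenyl group over C5=C6 (step 11) and by aprotic conditions that give a 5-endo vinyl anion no proton. O- rather than C-acylation follows from the hard acyl chloride and the naked enolate at fully substituted C3.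

Step 13
Reactants: 19 the bis(enol ether)
Product: 20 C7 ketone (ring A diene unchanged)
Conditions: (CO2H)2 (0.1 M aq.), THF, 0 °C
Reagents that add atoms: water, O
Why: Acid-catalysed enol ether hydrolysis, in which the simple trisubstituted ring B enol ether is C-protonated far faster than the ring A enol ether, whose protonation site C2 is fully substituted and deactivated by the pivaloyloxy group.

Step 14
Reactants: 20 the C7 ketone
Product: 21 (7S)-alcohol (equatorial C7–OH)
Conditions: SmI2 (2.5 equiv), H2O, THF, 0 °C
Reagents that add atoms: none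
Why: Single-electron ketyl reduction under thermodynamic control, as in dissolving-metal reductions: the C7 oxygen takes the equatorial position away from the axial C20 methyl and C4, whereas hydride reagents would attack along the open equatorial direction and give the axial epimer.

Step 15
Reactants: 21 the (7S)-alcohol
Product: 22 (7S)-acetate
Conditions: Ac2O, DMAP, pyridine, CH2Cl2, 23 °C
Reagents that add atoms: acetic anhydride, CC(=O)OC(C)=O
Why: DMAP-catalysed acylation (esterification) of the unhindered equatorial secondary alcohol with retention at C7.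

Step 16
Reactants: 22 the acetate
Product: 25 CNP0180040.1 (target diosphenol), via epoxide 23 (not isolated), via diketone 24 (not isolated)
Conditions: dimethyldioxirane (1.1 equiv), acetone, −78 → −20 °C; then pH 7 aqueous buffer, 23 °C
Reagents that add atoms: dimethyldioxirane, CC1(C)OO1; water, O
Why: Rubottom-type epoxidation of the most electron-rich alkene (the tetrasubstituted C2=C3 enol ether/enol ester); the 2-acyloxy-3-methoxy oxirane collapses with loss of pivalate and methanol to the 2,3-diketone, which can enolise only toward C1 because C4 bears no hydrogen.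

**Compound list**

1 | methyl hydrogen (R)-3-methylglutarate [(3R)-5-methoxy-3-methyl-5-oxopentanoic acid] | OC(=O)C[C@@H](C)CC(=O)OC | starting material
2 | methyl (3S)-4-iodo-3-methylbutanoate | IC[C@@H](C)CC(=O)OC | intermediate
3 | [(2S)-4-methoxy-2-methyl-4-oxobutyl]triphenylphosphonium iodide | COC(=O)C[C@H](C)C[P+](c1ccccc1)(c1ccccc1)c1ccccc1.[I-] | intermediate
4 | (1E)-3-(tert-butyldimethylsilyloxy)-N,N-dimethylbuta-1,3-dien-1-amine | CN(C)/C=C/C(=C)O[Si](C)(C)C(C)(C)C | starting material
5 | (2E)-2-methylbut-2-enal (tiglic aldehyde) | C/C=C(\C)C=O | starting material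
6 | (1S,2R,6R)-4-(tert-butyldimethylsilyloxy)-2-(dimethylamino)-1,6-dimethylcyclohex-3-ene-1-carbaldehyde | O=C[C@@]1(C)[C@H](C)CC(O[Si](C)(C)C(C)(C)C)=C[C@H]1N(C)C | intermediate
7 | methyl (3S,4Z)-5-[(1R,2R,6R)-4-(tert-butyldimethylsilyloxy)-2-(dimethylamino)-1,6-dimethylcyclohex-3-en-1-yl]-3-methylpent-4-enoate | COC(=O)C[C@H](C)/C=C\[C@@]1(C)[C@H](C)CC(O[Si](C)(C)C(C)(C)C)=C[C@H]1N(C)C | intermediate
8 | saturated silyl enol ether (C11–C12 single bond; not isolated) | COC(=O)C[C@H](C)CC[C@@]1(C)[C@H](C)CC(O[Si](C)(C)C(C)(C)C)=C[C@H]1N(C)C | intermediate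
9 | methyl (3R)-5-[(1S,6R)-1,6-dimethyl-4-oxocyclohex-2-en-1-yl]-3-methylpentanoate | O=C1C=C[C@@](C)(CC[C@@H](C)CC(=O)OC)[C@H](C)C1 | intermediate
10 | α′-hydroxy enone (C7–OH trans to the C17 methyl) | O=C1C=C[C@@](C)(CC[C@@H](C)CC(=O)OC)[C@H](C)[C@H]1O | intermediate
11 | α′-methoxy enone | O=C1C=C[C@@](C)(CC[C@@H](C)CC(=O)OC)[C@H](C)[C@H]1OC | intermediate
12 | 2,3-dibromoprop-1-ene | C=C(Br)CBr | starting material
13 | α′-(2-bromoallyl)-α′-methoxy enone (arm trans to the C17 methyl) | O=C1C=C[C@@](C)(CC[C@@H](C)CC(=O)OC)[C@H](C)[C@@]1(OC)CC(Br)=C | intermediate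
14 | bridged ketone with exocyclic C5=C19 methylene | C=C1C[C@@]2(OC)C(=O)C[C@@H]1[C@@](C)(CC[C@@H](C)CC(=O)OC)[C@@H]2C | intermediate
15 | bridged ketone, 1-methoxybicyclo[2.2.2]oct-5-en-2-one type with C5(Me)=C6 | CC1=C[C@@]2(OC)C(=O)C[C@@H]1[C@@](C)(CC[C@@H](C)CC(=O)OC)[C@@H]2C | intermediate
16 | methoxyallene (1-methoxypropa-1,2-diene) | COC=C=C | starting material
17 | 1-methoxyallenyl carbinol (allenyl syn to C5=C6) | CC1=C[C@@]2(OC)[C@@](O)(C(OC)=C=C)C[C@@H]1[C@@](C)(CC[C@@H](C)CC(=O)OC)[C@@H]2C | intermediate
18 | potassium enolate of the cis-decalin (not isolated) | C=C1C(OC)=C([O-])C[C@@H]2[C@@](C)(CC[C@@H](C)CC(=O)OC)[C@H](C)C(OC)=C[C@]12C.[K+] | intermediate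
19 | ring A enol pivalate, ring B methyl enol ether | C=C1C(OC)=C(OC(=O)C(C)(C)C)C[C@@H]2[C@@](C)(CC[C@@H](C)CC(=O)OC)[C@H](C)C(OC)=C[C@]12C | intermediate
20 | C7 ketone | C=C1C(OC)=C(OC(=O)C(C)(C)C)C[C@@H]2[C@@](C)(CC[C@@H](C)CC(=O)OC)[C@H](C)C(=O)C[C@]12C | intermediate
21 | (7S)-alcohol | C=C1C(OC)=C(OC(=O)C(C)(C)C)C[C@@H]2[C@@](C)(CC[C@@H](C)CC(=O)OC)[C@H](C)[C@@H](O)C[C@]12C | intermediate
22 | (7S)-acetate | C=C1C(OC)=C(OC(=O)C(C)(C)C)C[C@@H]2[C@@](C)(CC[C@@H](C)CC(=O)OC)[C@H](C)[C@@H](OC(C)=O)C[C@]12C | intermediate
23 | C2–C3 epoxide (oxirane configuration immaterial; not isolated) | C=C1C2(OC)OC2(OC(=O)C(C)(C)C)C[C@@H]3[C@@](C)(CC[C@@H](C)CC(=O)OC)[C@H](C)[C@@H](OC(C)=O)C[C@]13C | intermediate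
24 | 2,3-diketone (not isolated) | C=C1C(=O)C(=O)C[C@@H]2[C@@](C)(CC[C@@H](C)CC(=O)OC)[C@H](C)[C@@H](OC(C)=O)C[C@]12C | intermediate
25 | CNP0180040.1, (5S,7S,8S,9R,10R,13R) | C=C1C(=O)C(O)=C[C@@H]2[C@@](C)(CC[C@@H](C)CC(=O)OC)[C@H](C)[C@@H](OC(C)=O)C[C@]12C | target

**Totals**

Total steps: 16. Longest linear sequence: 15 steps (steps 1, 2 and 4–16, from 1).

**Steps most likely to fail**

Step 12 (key step). The alkoxide may cyclise 5-endo onto the allene terminus, or expel the allenyl anion by retro-addition, before the [3,3] shift takes place. The fallback leaves the charged manifold and sets out from 17. Silylation (TMSOTf, 2,6-lutidine, CH2Cl2, −78 °C) should give the trimethylsilyl ether of the carbinol F1. Heating F1 (o-dichlorobenzene, 160 °C, N,O-bis(trimethylsilyl)acetamide as acid scavenger) should effect a neutral siloxy-Cope rearrangement to the ring A trimethylsilyl dienol ether F2. KOt-Bu (THF, −78 °C) then releases enolate 18, and PivCl returns the route at 19.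

Step 3. Slow cycloaddition of the trisubstituted enal may let the uncatalysed background reaction erode the enantiomeric purity. The fallback changes diene and activation mode and sets out from 5. But-3-en-2-one, TIPSOTf and Et3N should give 2-(triisopropylsilyloxy)buta-1,3-diene F3. With 5, under the oxazaborolidinium triflimide made from (S)-diphenylprolinol, o-tolylboronic acid and HNTf2 (CH2Cl2, −78 °C), F3 should give the 1,6-dimethyl-4-(triisopropylsilyloxy)cyclohex-3-ene-1-carbaldehyde F4, configured at the two methyl-bearing carbons as in 6. Wittig reaction with 3 (as step 4) gives the Z-alkene F5, and diimide reduction gives the saturated triisopropylsilyl enol ether F6. Saegusa oxidation (Pd(OAc)2, MeCN) returns the route at 9.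

Step 14. Facial control may be poor, so that the axial C7 alcohol forms, or the enol pivalate may be cleaved by the reductant. The fallback accepts kinetic control and then inverts, setting out from 20. NaBH4 (MeOH, −20 °C) should attack along the equatorial direction and give the axial (7R)-alcohol F7. Mitsunobu reaction of F7 with AcOH (PPh3, DIAD, toluene, 0 → 23 °C) inverts C7 and returns the route directly at 22.

**Further compounds**

F1 | step 12 | trimethylsilyl ether of carbinol 17 | CC1=C[C@@]2(OC)[C@@](O[Si](C)(C)C)(C(OC)=C=C)C[C@@H]1[C@@](C)(CC[C@@H](C)CC(=O)OC)[C@@H]2C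
F2 | step 12 | ring A trimethylsilyl dienol ether (2-trimethylsilyloxy analogue of 19) | C=C1C(OC)=C(O[Si](C)(C)C)C[C@@H]2[C@@](C)(CC[C@@H](C)CC(=O)OC)[C@H](C)C(OC)=C[C@]12C
F3 | step 3 | 2-(triisopropylsilyloxy)buta-1,3-diene | C=CC(=C)O[Si](C(C)C)(C(C)C)C(C)C
F4 | step 3 | 1,6-dimethyl-4-(triisopropylsilyloxy)cyclohex-3-ene-1-carbaldehyde (methyls cis) | O=C[C@@]1(C)[C@H](C)CC(O[Si](C(C)C)(C(C)C)C(C)C)=CC1
F5 | step 3 | Z-alkene from F4 and 3 | COC(=O)C[C@H](C)/C=C\[C@@]1(C)[C@H](C)CC(O[Si](C(C)C)(C(C)C)C(C)C)=CC1
F6 | step 3 | saturated triisopropylsilyl enol ether | COC(=O)C[C@H](C)CC[C@@]1(C)[C@H](C)CC(O[Si](C(C)C)(C(C)C)C(C)C)=CC1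
F7 | step 14 | axial (7R)-alcohol, C7 epimer of 21 | C=C1C(OC)=C(OC(=O)C(C)(C)C)C[C@@H]2[C@@](C)(CC[C@@H](C)CC(=O)OC)[C@H](C)[C@H](O)C[C@]12C
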